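Four flasks hold the same amounts, 0.24 M of starting material and 0.240 M of partner, and differ in their temperature history. Two earlier runs show how target grows at other charges.

| flask | starting material | partner | free catalyst | second catalyst | temperature | remark | time |
|---|---|---|---|---|---|---|---|
| north-west | 0.12 M | 0.24 M | 12 mM | 6 mM | 110 °C | run made earlier |  |
| south-east | 0.18 M | 0.24 M | 12 mM | 6 mM | 132 °C | run made earlier |  |
| noon | 0.24 M | 0.240 M | 12 mM | 6.0 mM | 120 °C |  | 1.0 h |
| winter | 0.24 M | 0.240 M | 12 mM | 6.0 mM | 100 °C |  | 1.0 h |
| dawn | 0.24 M | 0.240 M | 12 mM | 6.0 mM | 140 °C |  | 1.0 h |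
| summer | 0.24 M | 0.240 M | 12 mM | 6.0 mM |  | at 100 °C until 30 min, from then on at 140 °C | 1.0 h |

| run | time / min | target / % |
|---|---|---|
| north-west | 3.00 | 6.1 |
| north-west | 10.0 | 29.3 |
| north-west | 15.0 | 42.9 |
| north-west | 25.0 | 62.8 |
| north-west | 30.0 | 73.7 |
| north-west | 50.0 | 89.0 |
| north-west | 60.0 | 94.4 |
| south-east | 1.50 | 9.0 |
| south-east | 2.00 | 11.9 |
| south-east | 3.00 | 19.9 |
| south-east | 6.00 | 34.6 |
| south-east | 8.00 | 43.8 |
| south-east | 15.0 | 68.1 |
| south-east | 20.0 | 79.9 |

(readings scatter by 1 percentage point)

- the flask with the highest amount of target, in percent of the starting material charged ("all alike" if they lie within 1.5 percentage points) (noon / winter / dawn / summer / all alike)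
- final target, as a percentage of the starting material charged, in noon
- final target, as a percentage of the starting material charged, in winter
- final target, as a percentage of the starting material charged, in dawn
- final target, as a percentage of the starting material charged, in summer

The north-west run ends at 94.4 % of its charge, or 113 mM of target, yet its flask held 6 mM of second catalyst, and the candidate steps bind one second catalyst to each open intermediate. Target stands at 18.8 times the second catalyst charged. The two amounts fit because the target step hands the second catalyst back, so it works in rounds, like a pump with a small stroke.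

Its pace, the turnover frequency, is target made per minute per second catalyst charged. Read from the steep early stretch of each run, with the scatter of the readings:

north-west, 3.00 min to 10.0 min: 0.663 min⁻¹

south-east, 3.00 min to 6.00 min: 1.47 min⁻¹

The hotter run goes faster, which reads as an apparent activation energy of 46.7 kJ mol⁻¹. Each new flask needs 40.0 rounds to finish its charge. Rounds available over rounds needed then gives:

winter: 0.447 min⁻¹, share 67.1 %

noon: 0.963 min⁻¹, share 144 %

dawn: 1.92 min⁻¹, share 288 %

summer: share 178 %

This share is the round budget. The early pace does not hold, though: from 30.0 min to 60.0 min the north-west run manages 0.138 min⁻¹. The budget therefore serves here to rank flasks, and it is not a yield. This reckoning expects the order dawn, summer, noon, winter.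

The forecast, “That points to mild saturation”, named dawn, with 92 % in noon, 68 % in winter, 96 % in dawn and 93 % in summer.

The flasks give 88.9 % in noon, 65.7 % in winter, 96.7 % in dawn and 92.1 % in summer, so dawn holds the most.

    2 free catalyst ⇌ resting dimer, settled at all times (K = 67.5 L mol⁻¹, ΔH = −55.0 kJ mol⁻¹)
    second catalyst → spent catalyst (k = 8.31 × 10⁻⁵ min⁻¹, Ea = 118 kJ mol⁻¹)
    partner + catalyst intermediate → second catalyst + target (k = 5.78 L mol⁻¹ min⁻¹, Ea = 49.0 kJ mol⁻¹)
    starting material + free catalyst ⇌ free catalyst + open intermediate (K = 2.60, k = 26.1 L mol⁻¹ min⁻¹, Ea = 69.0 kJ mol⁻¹, ΔH = −29.0 kJ mol⁻¹)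
    second catalyst + open intermediate ⇌ catalyst intermediate (K = 56.0 L mol⁻¹, k = 13.2 L mol⁻¹ min⁻¹, Ea = 54.0 kJ mol⁻¹, ΔH = 14.0 kJ mol⁻¹)
    (constants at 100 °C)

Winter has not come to rest at 1.00 h: it still holds 9.97 % starting material and 23.1 % open intermediate, and after 10.0 h its target reaches 99.0 %. Dawn gains 3.0 percentage points over the same stretch, reaching 99.7 %, while its second catalyst drops from 70.7 % to 15.8 %. The spread between them shrinks from 31 points to 0.70 points. Dawn's lead over summer is 4.6 points at the hour, and summer's target moves by 5 points at 0.220 M of partner.

A neighbour of winter with 0.0024 M of second catalyst has, at winter's pace, a budget of 26.8 %, which ranks it below winter. That flask gives 36.2 %, less than winter's 65.7 % and 9.4 points above its budget, with 45.0 % standing as open intermediate.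

(The runs stem from a simulated flask with constants of no real substance; the scatter is artificial.)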